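**Plan**

- Numbering: the target is a 2-methoxy-6,7-dimethyl-8-aryl-1,4-naphthoquinone; ring A is the quinone ring, ring B the benzo ring, ring C the 2,4,5-trimethoxyphenyl group on C8.
- Retrosynthesis: the quinone goes back to its hydroquinone; the C4–C4a bond of ring A is cut to give a 4-aryl-4-hydroxy-3-methoxycyclobutenone; the C1–C8a bond is cut to an aryllithium plus 3-methoxycyclobutene-1,2-dione; the C8–C1'' biaryl bond is cut last.
- Enabling feature: C1–C4 of ring A, with oxygen on C1 and C4, methoxy on C2 and hydrogen on C3, are the four carbons of methyl semisquarate; ring B has one free ortho carbon (the future C4a), the other (C8) carrying ring C.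
- Forward: ring B is fitted with Cl and OTf from 2,3-dimethylphenol, ring C is coupled on, the four-membered ring is attached through the aryllithium, and ring A is closed last by thermal ring expansion; oxidation finishes.
- Stereochemistry: the target has no stereocenter; the carbinol center of the cyclobutenone is racemic and disappears in the ring expansion.

Key step: step 6

Remark: the C8–C1'' axis has three ortho substituents and may rotate slowly; the target is specified without axial configuration, so no axial control is attempted.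

**Step 1**
Reactants: 1 2,3-dimethylphenol
Product: 2 6-chloro-2,3-dimethylphenol
Conditions: SO2Cl2 (1.05 equiv), 2,2,6,6-tetramethylpiperidine (2 mol %), toluene, 65 °C
Reagents that add atoms: sulfuryl chloride, O=S(=O)(Cl)Cl
Why: Amine-catalysed ortho-selective electrophilic chlorination of a phenol; the hindered secondary amine, hydrogen-bonded to the phenolic OH, should direct chlorine to C6, the only free ortho carbon, in preference to the para carbon C4.

**Step 2**
Reactants: 2 6-chloro-2,3-dimethylphenol
Product: 3 6-chloro-2,3-dimethylphenyl trifluoromethanesulfonate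
Conditions: Tf2O, pyridine, CH2Cl2, 0 °C to rt
Reagents that add atoms: trifluoromethanesulfonic anhydride, O=S(=O)(OS(=O)(=O)C(F)(F)F)C(F)(F)F
Why: O-Sulfonylation (triflation) of a phenol, which turns the oxygen-bearing carbon into the cross-coupling site while the chloride stays as the later lithiation handle.

**Step 3**
Reactants: 3 6-chloro-2,3-dimethylphenyl trifluoromethanesulfonate; 4 (2,4,5-trimethoxyphenyl)boronic acid
Product: 5 1-chloro-3,4-dimethyl-2-(2,4,5-trimethoxyphenyl)benzene
Conditions: Pd(PPh3)4 (5 mol %), K3PO4, KBr, 1,4-dioxane/H2O (10:1), 90 °C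
Reagents that add atoms: none
Why: Suzuki–Miyaura coupling of an aryl triflate; zerovalent palladium carrying PPh3 inserts into the C–OTf bond far faster than into the C–Cl bond, so the chloride should survive untouched.

**Step 4**
Reactants: 6 dimethyl squarate (3,4-dimethoxycyclobut-3-ene-1,2-dione)
Product: 8 3-methoxycyclobut-3-ene-1,2-dione, via 4-hydroxy-2,3-dimethoxycyclobut-2-en-1-one 7 (not isolated)
Conditions: LiAlH(Ot-Bu)3 (1.05 equiv), THF, −78 to −20 °C; aq. HCl quench; then conc. HCl (cat.), CH2Cl2, rt
Reagents that add atoms: water, O (its oxygen becomes the new ketone oxygen; the carbinol oxygen leaves as water)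
Why: Mono-reduction of one squarate carbonyl by the hindered hydride, then acid-promoted loss of the carbinol hydroxyl and hydrolysis of the methoxy-stabilised cation with loss of methanol, the established route from squarate 1,2-adducts to 3-alkoxycyclobutenediones.

**Step 5**
Reactants: 5 1-chloro-3,4-dimethyl-2-(2,4,5-trimethoxyphenyl)benzene; 8 3-methoxycyclobut-3-ene-1,2-dione
Product: 10 4-[3,4-dimethyl-2-(2,4,5-trimethoxyphenyl)phenyl]-4-hydroxy-3-methoxycyclobut-2-en-1-one (racemic), via [3,4-dimethyl-2-(2,4,5-trimethoxyphenyl)phenyl]lithium 9 (not isolated)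
Conditions: lithium 4,4'-di-tert-butylbiphenylide (titrated stock solution, 2.1 equiv), THF, −78 °C; cannulate into 8 (1.2 equiv), THF, −78 °C; aq. NH4Cl
Reagents that add atoms: none
Why: Reductive lithiation of an aryl chloride by an arene radical anion, then 1,2-addition of the aryllithium to the ketone-like carbonyl next to the methoxy-bearing carbon and not to the vinylogous ester carbonyl, as is the rule for organolithium additions to 3-alkoxycyclobutenediones; the carbinol center forms racemic and is erased in step 6.

**Step 6**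
Reactants: 10 4-[3,4-dimethyl-2-(2,4,5-trimethoxyphenyl)phenyl]-4-hydroxy-3-methoxycyclobut-2-en-1-one
Product: 13 2-methoxy-6,7-dimethyl-8-(2,4,5-trimethoxyphenyl)naphthalene-1,4-diol, via aryl(hydroxy)vinylketene 11 (not isolated), via 8aH-naphthalen-1-one tautomer 12 (not isolated)
Conditions: degassed p-xylene (0.02 M), reflux (138 °C), argon
Reagents that add atoms: none
Why: Heating opens the cyclobutenone by conrotatory 4π electrocyclic cleavage of the bond between the ring carbonyl carbon and the carbinol carbon to give the (Z)-aryl(hydroxy)vinylketene 11, the hydroxyl rotating outward as an electron donor so that ring B is turned inward next to the ketene carbon. A thermal disrotatory 6π electrocyclization then joins the ketene carbon to C4a, closing ring A as the six-membered dienone 12, and enolization together with rearomatization of ring B gives hydroquinone 13. The closest known reaction type is the Moore rearrangement of 4-aryl-4-hydroxycyclobutenones to naphthohydroquinones. No stereocenter is set: the racemic carbinol center of 10 becomes sp2 in 11 and the transient sp3 ring-fusion carbon of 12 is lost on tautomerization. The selectivity needed is the site of ring closure and the placement of the methoxy group; the first is secured because the only other ortho carbon of ring B carries ring C, the second because step 5 placed the aryl group on the carbon next to the methoxy-bearing carbon, which makes that carbon C2, beside C1 on the ring C side. Dilute, oxygen-free solution should keep the ketene from intermolecular trapping and the hydroquinone from premature oxidation.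

**Step 7**
Reactants: 13 2-methoxy-6,7-dimethyl-8-(2,4,5-trimethoxyphenyl)naphthalene-1,4-diol
Product: 14 2-methoxy-6,7-dimethyl-8-(2,4,5-trimethoxyphenyl)naphthalene-1,4-dione
Conditions: Ag2O, MgSO4, Et2O, rt
Reagents that add atoms: none
Why: Two-electron oxidation of a 1,4-hydroquinone to the quinone by Ag2O, mild enough to leave the electron-rich trimethoxyphenyl ring untouched.

**Compound list**

1 | 2,3-dimethylphenol | Cc1cccc(O)c1C | starting material
2 | 6-chloro-2,3-dimethylphenol | Cc1ccc(Cl)c(O)c1C | intermediate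
3 | 6-chloro-2,3-dimethylphenyl trifluoromethanesulfonate | Cc1ccc(Cl)c(OS(=O)(=O)C(F)(F)F)c1C | intermediate
4 | (2,4,5-trimethoxyphenyl)boronic acid | COc1cc(OC)c(B(O)O)cc1OC | starting material
5 | 1-chloro-3,4-dimethyl-2-(2,4,5-trimethoxyphenyl)benzene | Cc1ccc(Cl)c(-c2cc(OC)c(OC)cc2OC)c1C | intermediate
6 | dimethyl squarate (3,4-dimethoxycyclobut-3-ene-1,2-dione) | COC1=C(OC)C(=O)C1=O | starting material
7 | 4-hydroxy-2,3-dimethoxycyclobut-2-en-1-one (racemic) | COC1=C(OC)C(=O)C1O | intermediate (not isolated)
8 | 3-methoxycyclobut-3-ene-1,2-dione | COC1=CC(=O)C1=O | intermediate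
9 | [3,4-dimethyl-2-(2,4,5-trimethoxyphenyl)phenyl]lithium | [Li]c1ccc(C)c(C)c1-c1cc(OC)c(OC)cc1OC | intermediate (not isolated)
10 | 4-[3,4-dimethyl-2-(2,4,5-trimethoxyphenyl)phenyl]-4-hydroxy-3-methoxycyclobut-2-en-1-one (racemic) | COC1=CC(=O)C1(O)c1ccc(C)c(C)c1-c1cc(OC)c(OC)cc1OC | intermediate
11 | (3Z)-4-[3,4-dimethyl-2-(2,4,5-trimethoxyphenyl)phenyl]-4-hydroxy-3-methoxybuta-1,3-dien-1-one | O=C=C/C(OC)=C(\c1ccc(C)c(C)c1-c1cc(OC)c(OC)cc1OC)O | intermediate (not isolated)
12 | 4-hydroxy-3-methoxy-6,7-dimethyl-5-(2,4,5-trimethoxyphenyl)-8aH-naphthalen-1-one (racemic) | COC1=CC(=O)C2C=C(C)C(C)=C(c3cc(OC)c(OC)cc3OC)C2=C1O | intermediate (not isolated)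
13 | 2-methoxy-6,7-dimethyl-8-(2,4,5-trimethoxyphenyl)naphthalene-1,4-diol | COc1cc(O)c2cc(C)c(C)c(-c3cc(OC)c(OC)cc3OC)c2c1O | intermediate
14 | 2-methoxy-6,7-dimethyl-8-(2,4,5-trimethoxyphenyl)naphthalene-1,4-dione | COC1=CC(=O)c2cc(C)c(C)c(-c3cc(OC)c(OC)cc3OC)c2C1=O | target

**Step count**

Total steps: 7. Longest linear sequence: 6 steps (steps 1, 2, 3, 5, 6, 7 from 2,3-dimethylphenol); step 4 is a one-step side branch.

**Steps most likely to fail**

1. Step 5. Electron transfer may not stop at the C–Cl bond and may cleave aryl methyl ethers. Carried-over reductant may reduce the dione. The crowded aryllithium may act as a base or add in the conjugate sense.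

   The fallback attaches the four-membered ring before ring C, so that a simple bromine–lithium exchange serves. It sets out from 1 and comes back at 14.
   - Ortho-bromination of 1 (NBS, cat. i-Pr2NH, CH2Cl2) would give 6-bromo-2,3-dimethylphenol F1.
   - Protection (MOMCl, i-Pr2NEt) would give 1-bromo-2-(methoxymethoxy)-3,4-dimethylbenzene F2.
   - Exchange with n-BuLi in THF at −78 °C would give [2-(methoxymethoxy)-3,4-dimethylphenyl]lithium F3.
   - Addition of F3 to 8 would give 4-hydroxy-3-methoxy-4-[2-(methoxymethoxy)-3,4-dimethylphenyl]cyclobut-2-en-1-one F4.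
   - The same thermal ring expansion would give 2-methoxy-8-(methoxymethoxy)-6,7-dimethylnaphthalene-1,4-diol F5.
   - Ag2O would give 2-methoxy-8-(methoxymethoxy)-6,7-dimethylnaphthalene-1,4-dione F6.
   - HCl in MeOH would remove the acetal to give 8-hydroxy-2-methoxy-6,7-dimethylnaphthalene-1,4-dione F7.
   - Tf2O and pyridine would give 7-methoxy-2,3-dimethyl-5,8-dioxo-5,8-dihydronaphthalen-1-yl trifluoromethanesulfonate F8.
   - Suzuki–Miyaura coupling of F8 with 4 (Pd(PPh3)4, K3PO4, 1,4-dioxane) would give 14.

2. Step 3. Oxidative addition at a triflate flanked by chlorine and methyl may be slow. The electron-rich boronic acid may then be lost to protodeboronation and the triflate to S–O hydrolysis.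

   The fallback is a Negishi coupling, which sets out from 3 and comes back at 5.
   - Purchased 1-bromo-2,4,5-trimethoxybenzene F9 would be exchanged with n-BuLi (THF, −78 °C) to (2,4,5-trimethoxyphenyl)lithium F10.
   - Transmetalation with ZnCl2 would give chlorido(2,4,5-trimethoxyphenyl)zinc F11.
   - Coupling of F11 with 3 under PdCl2(dppf) in THF at 60 °C would give 5, with the C–Cl bond again left alone.

3. Step 4. The small methyl semisquarate may be over-reduced, hydrolysed at its vinylogous ester, or lost through volatility and oligomerization on isolation.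

   The fallback uses the sturdier isopropyl series and exchanges the alkoxy group at the end. It sets out from 9 (made from 5 as in step 5) and comes back at 14.
   - Purchased diisopropyl squarate F12 would be reduced with LiAlH(Ot-Bu)3 to 4-hydroxy-2,3-di(propan-2-yloxy)cyclobut-2-en-1-one F13.
   - Acid would convert F13 to 3-(propan-2-yloxy)cyclobut-3-ene-1,2-dione F14.
   - Addition of 9 would give 4-[3,4-dimethyl-2-(2,4,5-trimethoxyphenyl)phenyl]-4-hydroxy-3-(propan-2-yloxy)cyclobut-2-en-1-one F15.
   - Thermolysis would give 6,7-dimethyl-2-(propan-2-yloxy)-8-(2,4,5-trimethoxyphenyl)naphthalene-1,4-diol F16.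
   - Ag2O would give 6,7-dimethyl-2-(propan-2-yloxy)-8-(2,4,5-trimethoxyphenyl)naphthalene-1,4-dione F17.
   - Acid-catalysed alkoxy exchange of this vinylogous ester (MeOH, cat. H2SO4, 50 °C) would give 14.

**Further compounds**

F1 | step 5 | 6-bromo-2,3-dimethylphenol | Cc1ccc(Br)c(O)c1C
F2 | step 5 | 1-bromo-2-(methoxymethoxy)-3,4-dimethylbenzene | COCOc1c(Br)ccc(C)c1C
F3 | step 5 | [2-(methoxymethoxy)-3,4-dimethylphenyl]lithium | [Li]c1ccc(C)c(C)c1OCOC
F4 | step 5 | 4-hydroxy-3-methoxy-4-[2-(methoxymethoxy)-3,4-dimethylphenyl]cyclobut-2-en-1-one (racemic) | COCOc1c(C)c(C)ccc1C1(O)C(OC)=CC1=O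
F5 | step 5 | 2-methoxy-8-(methoxymethoxy)-6,7-dimethylnaphthalene-1,4-diol | COCOc1c(C)c(C)cc2c(O)cc(OC)c(O)c12
F6 | step 5 | 2-methoxy-8-(methoxymethoxy)-6,7-dimethylnaphthalene-1,4-dione | COCOc1c(C)c(C)cc2C(=O)C=C(OC)C(=O)c12
F7 | step 5 | 8-hydroxy-2-methoxy-6,7-dimethylnaphthalene-1,4-dione | COC1=CC(=O)c2cc(C)c(C)c(O)c2C1=O
F8 | step 5 | 7-methoxy-2,3-dimethyl-5,8-dioxo-5,8-dihydronaphthalen-1-yl trifluoromethanesulfonate | COC1=CC(=O)c2cc(C)c(C)c(OS(=O)(=O)C(F)(F)F)c2C1=O
F9 | step 3 | 1-bromo-2,4,5-trimethoxybenzene (purchased) | COc1cc(OC)c(Br)cc1OC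
F10 | step 3 | (2,4,5-trimethoxyphenyl)lithium | [Li]c1cc(OC)c(OC)cc1OC
F11 | step 3 | chlorido(2,4,5-trimethoxyphenyl)zinc | COc1cc(OC)c([Zn]Cl)cc1OC
F12 | step 4 | diisopropyl squarate (purchased) | CC(C)OC1=C(OC(C)C)C(=O)C1=O
F13 | step 4 | 4-hydroxy-2,3-di(propan-2-yloxy)cyclobut-2-en-1-one (racemic) | CC(C)OC1=C(OC(C)C)C(=O)C1O
F14 | step 4 | 3-(propan-2-yloxy)cyclobut-3-ene-1,2-dione | CC(C)OC1=CC(=O)C1=O
F15 | step 4 | 4-[3,4-dimethyl-2-(2,4,5-trimethoxyphenyl)phenyl]-4-hydroxy-3-(propan-2-yloxy)cyclobut-2-en-1-one (racemic) | CC(C)OC1=CC(=O)C1(O)c1ccc(C)c(C)c1-c1cc(OC)c(OC)cc1OC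
F16 | step 4 | 6,7-dimethyl-2-(propan-2-yloxy)-8-(2,4,5-trimethoxyphenyl)naphthalene-1,4-diol | CC(C)Oc1cc(O)c2cc(C)c(C)c(-c3cc(OC)c(OC)cc3OC)c2c1O
F17 | step 4 | 6,7-dimethyl-2-(propan-2-yloxy)-8-(2,4,5-trimethoxyphenyl)naphthalene-1,4-dione | CC(C)OC1=CC(=O)c2cc(C)c(C)c(-c3cc(OC)c(OC)cc3OC)c2C1=O
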